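**Retrosynthetic overview**
1. Target 13 ⇐ flavone-5,6-quinone 12: one hydrogenation reduces the quinone and removes both benzyl groups.
2. 12 ⇐ 1,3-diketone 9: key disconnection O1–C8a. Ring C is closed by oxidative C–O bond formation (catechol → ortho-quinone → oxa-Michael addition of the diketone enol oxygen to the only CH of ring A), so the hydroxyl ortho to the ketone stays free and becomes 5-OH.
3. 9 ⇐ ketone 6 + ester 8: crossed Claisen condensation (future C2–C3 bond).
4. 6 ⇐ 1 + 2 (ortho-lithiation/Weinreb acylation, then chelation-controlled double O-demethylation); 8 ⇐ 7 (benzylation).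
5. Ring order: rings A and B are bought; ring C is the only ring made (step 5).

Assumption: the target is planar and achiral, so "single enantiomer" is taken as the compound as drawn; the one stereocentre on the way (C2 of diketone 9, racemic) becomes sp2 in step 5.

**Step 1**
Reactants: 1 1,2,3,4-tetramethoxybenzene; 2 N,2-dimethoxy-N-methylacetamide
Product: 4 2-methoxy-1-(2,3,4,5-tetramethoxyphenyl)ethan-1-one, via aryllithium 3 (not isolated)
Conditions: n-BuLi (1.1 equiv), TMEDA, THF, 0 °C, 1 h; then 2, −78 → 0 °C; 1 M HCl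
Reagents that add atoms: none
Why: Directed ortho-metalation puts lithium next to a methoxy group at one of the two equivalent free positions of 1, and the Weinreb ketone synthesis stops at the ketone because the chelated tetrahedral adduct survives until the acid quench.

**Step 2**
Reactants: 4 2-methoxy-1-(2,3,4,5-tetramethoxyphenyl)ethan-1-one
Product: 6 1-(2,3-dihydroxy-4,5-dimethoxyphenyl)-2-methoxyethan-1-one, via chloroborole chelate 5 (not isolated)
Conditions: BCl3 (2.5 equiv), CH2Cl2, −78 → 20 °C; then H2O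
Reagents that add atoms: none
Why: Chelation-controlled ether cleavage: BCl3 bound to the ketone oxygen cleaves the ortho methoxy group, the resulting aryloxyboron chloride reaches only the neighbouring 3-methoxy group and closes dioxaborole 5, after which boron cannot reach the 4- and 5-methoxy groups (the same selectivity type as the known conversion of 2,3,4-trimethoxybenzaldehyde into 2,3-dihydroxy-4-methoxybenzaldehyde).

**Step 3**
Reactants: 7 methyl 3,5-dihydroxy-4-methoxybenzoate
Product: 8 methyl 3,5-bis(benzyloxy)-4-methoxybenzoate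
Conditions: BnBr (2.4 equiv), K2CO3, DMF, 60 °C
Reagents that add atoms: benzyl bromide, BrCc1ccccc1
Why: Williamson ether synthesis on the two equivalent phenols; the methyl ester and the central methyl ether are untouched by K2CO3.

**Step 4**
Reactants: 6 1-(2,3-dihydroxy-4,5-dimethoxyphenyl)-2-methoxyethan-1-one; 8 methyl 3,5-bis(benzyloxy)-4-methoxybenzoate
Product: 9 rac-1-[3,5-bis(benzyloxy)-4-methoxyphenyl]-3-(2,3-dihydroxy-4,5-dimethoxyphenyl)-2-methoxypropane-1,3-dione
Conditions: LiN(SiMe3)2 (4.5 equiv), THF, −78 °C → rt, Ar; cold 1 M HCl to pH 4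
Reagents that add atoms: none
Why: Crossed Claisen condensation of a polylithiated hydroxyaryl ketone: excess amide base gives the catecholate–enolate trianion, its carbon enolate is the only centre the non-enolisable ester 8 can acylate productively, and deprotonation of the new 1,3-diketone drives the equilibrium (C2 forms racemic and later becomes sp2).

**Step 5**
Reactants: 9 rac-1-[3,5-bis(benzyloxy)-4-methoxyphenyl]-3-(2,3-dihydroxy-4,5-dimethoxyphenyl)-2-methoxypropane-1,3-dione
Product: 12 2-[3,5-bis(benzyloxy)-4-methoxyphenyl]-3,7,8-trimethoxy-4H-chromene-4,5,6-trione, via diketone ortho-quinone 10 (not isolated), via dibenzyl catechol flavone 11 (not isolated)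
Conditions: Ag2O (2.5 equiv), 2,6-lutidine (1 equiv), 4 Å MS, MeCN (0.02 M), 0 °C → rt, dark, Ar; filter (Celite), used crude
Reagents that add atoms: none
Why: Proposed new method: Ag2O oxidises only the catechol of 9 (aryl ethers and the diketone are inert) to the 3-acyl-ortho-quinone 10, whose single ring CH is the β-carbon of both the ring enone and the exocyclic aroyl enone, so the enol oxygen of the lutidine-equilibrated diketone adds there in a 6-endo oxa-Michael step (attack through carbon or the other oxygen would give four-membered rings, and hemiketal formation at the quinone carbonyl is reversible), tautomerisation restores the catechol as flavone 11 with the former ketone-ortho hydroxyl at C5, and the second equivalent of Ag2O takes the electron-rich 11 to the vinylogous-ester-stabilised quinone 12 so that a single oxidation level is isolated; the closest known reaction types are the intramolecular 1,4-addition of tethered heteroatom nucleophiles to ortho-quinones (cyclodopa formation, oxidative lactonisation of dihydrocaffeic acids) and the oxidative cyclisation of 2,3'-dihydroxybenzophenones to xanthones, whereas closure of flavone ring C by a diketone enol oxygen on an ortho-quinone is, to my knowledge, not described.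

**Step 6**
Reactants: 12 2-[3,5-bis(benzyloxy)-4-methoxyphenyl]-3,7,8-trimethoxy-4H-chromene-4,5,6-trione
Product: 13 5,6,3',5'-tetrahydroxy-3,7,8,4'-tetramethoxyflavone
Conditions: H2 (1 atm), 10% Pd/C, EtOAc–MeOH, rt; filter under Ar
Reagents that add atoms: none
Why: Catalytic hydrogenation reduces the ortho-quinone to the catechol and hydrogenolyses both benzyl ethers in one operation, while the tetrasubstituted vinylogous-ester C2=C3 bond and the methyl ethers are inert at 1 atm.

**Compound list**
1 | 1,2,3,4-tetramethoxybenzene | COc1ccc(OC)c(OC)c1OC | starting material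
2 | N,2-dimethoxy-N-methylacetamide | COCC(=O)N(C)OC | starting material
3 | (2,3,4,5-tetramethoxyphenyl)lithium | [Li]c1cc(OC)c(OC)c(OC)c1OC | intermediate
4 | 2-methoxy-1-(2,3,4,5-tetramethoxyphenyl)ethan-1-one | COCC(=O)c1cc(OC)c(OC)c(OC)c1OC | intermediate
5 | 1-(2-chloro-6,7-dimethoxy-1,3,2-benzodioxaborol-4-yl)-2-methoxyethan-1-one | COCC(=O)c1cc(OC)c(OC)c2OB(Cl)Oc12 | intermediate
6 | 1-(2,3-dihydroxy-4,5-dimethoxyphenyl)-2-methoxyethan-1-one | COCC(=O)c1cc(OC)c(OC)c(O)c1O | intermediate
7 | methyl 3,5-dihydroxy-4-methoxybenzoate | COC(=O)c1cc(O)c(OC)c(O)c1 | starting material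
8 | methyl 3,5-bis(benzyloxy)-4-methoxybenzoate | COC(=O)c1cc(OCc2ccccc2)c(OC)c(OCc2ccccc2)c1 | intermediate
9 | rac-1-[3,5-bis(benzyloxy)-4-methoxyphenyl]-3-(2,3-dihydroxy-4,5-dimethoxyphenyl)-2-methoxypropane-1,3-dione | COC(C(=O)c1cc(OC)c(OC)c(O)c1O)C(=O)c1cc(OCc2ccccc2)c(OC)c(OCc2ccccc2)c1 | intermediate
10 | rac-1-[3,5-bis(benzyloxy)-4-methoxyphenyl]-3-(3,4-dimethoxy-5,6-dioxocyclohexa-1,3-dien-1-yl)-2-methoxypropane-1,3-dione | COC(C(=O)C1=CC(OC)=C(OC)C(=O)C1=O)C(=O)c1cc(OCc2ccccc2)c(OC)c(OCc2ccccc2)c1 | intermediate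
11 | 2-[3,5-bis(benzyloxy)-4-methoxyphenyl]-5,6-dihydroxy-3,7,8-trimethoxy-4H-chromen-4-one | COc1c(OCc2ccccc2)cc(-c2oc3c(OC)c(OC)c(O)c(O)c3c(=O)c2OC)cc1OCc1ccccc1 | intermediate
12 | 2-[3,5-bis(benzyloxy)-4-methoxyphenyl]-3,7,8-trimethoxy-4H-chromene-4,5,6-trione | COC1=C(c2cc(OCc3ccccc3)c(OC)c(OCc3ccccc3)c2)OC2=C(C1=O)C(=O)C(=O)C(OC)=C2OC | intermediate
13 | 5,6,3',5'-tetrahydroxy-3,7,8,4'-tetramethoxyflavone, i.e. 2-(3,5-dihydroxy-4-methoxyphenyl)-5,6-dihydroxy-3,7,8-trimethoxy-4H-chromen-4-one | COc1c(O)cc(-c2oc3c(OC)c(OC)c(O)c(O)c3c(=O)c2OC)cc1O | target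

**Totals**
Total steps: 6. Longest linear sequence: 5 (steps 1, 2, 4, 5, 6).

**Three steps most likely to fail**

Step 5 (the new oxidative ring closure). The risks are slow enolisation of the 2-methoxy-1,3-diketone, intermolecular trapping or decomposition of quinone 10, and incomplete second oxidation. The fallback uses known chemistry only and forms the same O1–C8a bond by copper-catalysed intramolecular O-arylation; it sets out from 6 and comes back at 13. Compound 6 is benzylated (BnBr, K2CO3, DMF) to 1-[2,3-bis(benzyloxy)-4,5-dimethoxyphenyl]-2-methoxyethan-1-one F1. F1 is brominated at its only free ring position (NBS, MeCN, 0 °C) to 1-[2,3-bis(benzyloxy)-6-bromo-4,5-dimethoxyphenyl]-2-methoxyethan-1-one F2. Claisen condensation of F2 with 8 (LiN(SiMe3)2, THF) gives rac-1-[2,3-bis(benzyloxy)-6-bromo-4,5-dimethoxyphenyl]-3-[3,5-bis(benzyloxy)-4-methoxyphenyl]-2-methoxypropane-1,3-dione F3. Its enolate oxygen displaces the bromide (CuI (copper iodide), 1,10-phenanthroline, K2CO3, DMF, 100 °C; the established flavone synthesis from 1-(2-bromoaryl)-1,3-diketones) to give 5,6-bis(benzyloxy)-2-[3,5-bis(benzyloxy)-4-methoxyphenyl]-3,7,8-trimethoxy-4H-chromen-4-one F4. Hydrogenolysis of F4 under the conditions of step 6 gives 13.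

Step 4 (Claisen condensation on the unprotected catechol ketone). The risks are a poorly soluble, air-sensitive trianion and sluggish acylation by the ester. The fallback masks the catechol with groups that come off under neutral conditions; it sets out from 6 and comes back at 9. Compound 6 is allylated (allyl bromide, K2CO3, acetone) to 1-[2,3-bis(allyloxy)-4,5-dimethoxyphenyl]-2-methoxyethan-1-one F5. F5 condenses with 8 as a simple mono-enolate (LiN(SiMe3)2, 2.2 equiv, THF) to rac-1-[2,3-bis(allyloxy)-4,5-dimethoxyphenyl]-3-[3,5-bis(benzyloxy)-4-methoxyphenyl]-2-methoxypropane-1,3-dione F6. Pd(PPh3)4 (5 mol %) with PhSiH3 in CH2Cl2 at rt removes both allyl groups without touching the benzyl ethers and without acid, giving 9.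

Step 2 (double demethylation with BCl3). The risks are cleavage of the aliphatic methyl ether of the side chain, or stopping at the mono-phenol. The fallback avoids Lewis acid altogether by building the ketone on an already differentiated catechol; it sets out from 2 and comes back at 6. Commercial 2-hydroxy-3,4-dimethoxybenzaldehyde F7 undergoes Dakin oxidation (H2O2, NaOH) to 3,4-dimethoxybenzene-1,2-diol F8. F8 is protected (MOMCl, iPr2NEt, CH2Cl2) as 1,2-dimethoxy-3,4-bis(methoxymethoxy)benzene F9. Lithiation of F9 (n-BuLi, TMEDA, THF) goes ortho to the stronger OCH2OMe director, and acylation with 2 gives 1-[4,5-dimethoxy-2,3-bis(methoxymethoxy)phenyl]-2-methoxyethan-1-one F10. Catalytic HCl in MeOH at rt removes both acetals to give 6.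

**Further compounds**
F1 | step 5 | 1-[2,3-bis(benzyloxy)-4,5-dimethoxyphenyl]-2-methoxyethan-1-one | COCC(=O)c1cc(OC)c(OC)c(OCc2ccccc2)c1OCc1ccccc1
F2 | step 5 | 1-[2,3-bis(benzyloxy)-6-bromo-4,5-dimethoxyphenyl]-2-methoxyethan-1-one | COCC(=O)c1c(Br)c(OC)c(OC)c(OCc2ccccc2)c1OCc1ccccc1
F3 | step 5 | rac-1-[2,3-bis(benzyloxy)-6-bromo-4,5-dimethoxyphenyl]-3-[3,5-bis(benzyloxy)-4-methoxyphenyl]-2-methoxypropane-1,3-dione | COC(C(=O)c1c(Br)c(OC)c(OC)c(OCc2ccccc2)c1OCc1ccccc1)C(=O)c1cc(OCc2ccccc2)c(OC)c(OCc2ccccc2)c1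
F4 | step 5 | 5,6-bis(benzyloxy)-2-[3,5-bis(benzyloxy)-4-methoxyphenyl]-3,7,8-trimethoxy-4H-chromen-4-one | COc1c(OCc2ccccc2)cc(-c2oc3c(OC)c(OC)c(OCc4ccccc4)c(OCc4ccccc4)c3c(=O)c2OC)cc1OCc1ccccc1
F5 | step 4 | 1-[2,3-bis(allyloxy)-4,5-dimethoxyphenyl]-2-methoxyethan-1-one | COCC(=O)c1cc(OC)c(OC)c(OCC=C)c1OCC=C
F6 | step 4 | rac-1-[2,3-bis(allyloxy)-4,5-dimethoxyphenyl]-3-[3,5-bis(benzyloxy)-4-methoxyphenyl]-2-methoxypropane-1,3-dione | COC(C(=O)c1cc(OC)c(OC)c(OCC=C)c1OCC=C)C(=O)c1cc(OCc2ccccc2)c(OC)c(OCc2ccccc2)c1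
F7 | step 2 | 2-hydroxy-3,4-dimethoxybenzaldehyde | COc1ccc(C=O)c(O)c1OC
F8 | step 2 | 3,4-dimethoxybenzene-1,2-diol | COc1ccc(O)c(O)c1OC
F9 | step 2 | 1,2-dimethoxy-3,4-bis(methoxymethoxy)benzene | COCOc1ccc(OC)c(OC)c1OCOC
F10 | step 2 | 1-[4,5-dimethoxy-2,3-bis(methoxymethoxy)phenyl]-2-methoxyethan-1-one | COCC(=O)c1cc(OC)c(OC)c(OCOC)c1OCOC
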